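## Structural features

Sauriol B is a 9,9'-deoxy dibenzylbutane lignan: two benzene rings joined only by the open chain C7–C8–C8'–C7' (lignan numbering, C7 on ring A), with a methyl group (C9, C9') on C8 and on C8', and no ring besides the two arenes. Ring A is 3-methoxy-4,5-dihydroxyphenyl (a catechol) and ring B is 4-hydroxy-3,5-dimethoxyphenyl, so the two ends differ by a single O-methyl group far from the stereocentres. C8 and C8' are adjacent stereocentres, both R, each bearing H, CH3, a benzylic CH2 and the other methine; this is the like (threo-type) arrangement, so the chain has a local twofold axis through the middle of C8–C8'. Neither stereocentre has a heteroatom, a carbonyl group or an acidic hydrogen nearby, so nothing can direct a reagent or carry an auxiliary, nothing can epimerise, and an error cannot be repaired afterwards. The fragile parts are the catechol of ring A and the other electron-rich phenol, which oxidise readily to quinones and therefore stay masked until the last step. The real difficulty is absolute and relative control of two contiguous, purely hydrocarbon-substituted stereocentres while rings A and B are kept distinct. The key step exploits the fact that each of C8 and C8' is the retron of an aryl-conjugated trisubstituted alkene Ar–CH=C(CH3)–, and that the two retrons share the C8–C8' bond. The whole stereochemical problem therefore collapses into one flat (1E,3E)-1,4-diaryl-2,3-dimethylbuta-1,3-diene, whose two alkenes present the same face pattern to one chiral hydrogenation catalyst.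

## Logic of the disconnections

**17 back to 16.** The three phenolic O–H bonds are replaced by O–CH2Ph bonds. The reason is the air-sensitive catechol of ring A and the wish to keep free phenols away from cationic and low-valent metals. The gain is a robust, non-chelating intermediate. The forward step must cleave three O–benzyl bonds without touching the O–methyl bonds or the benzylic C7 and C7' carbons.

**16 back to 13 (key disconnection).** Four C–H bonds are cut: C8–H and C8'–H at the stereocentres, and one C–H at each of C7 and C7'. Both stereocentres disappear and 13 is achiral, yet it holds every carbon and oxygen atom of the target in its final place. The gain is from two contiguous stereocentres to none, with no oxygenated carbon to erase later. The forward step must add hydrogen 1,2 to each alkene with the same facial sense and with no 1,4-addition. It also needs 13 as the pure (E,E) isomer, because a Z alkene would give the opposite configuration at its carbon.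

**13 back to 5 and 10 (through 12 and 11).** The C8–C8' bond between two sp2 carbons and the two vinylic C–H bonds at C7 and C7' are cut. The cut lies on the local twofold axis and gives two halves of equal size that differ only in the ring. The five-membered metallacycle 12 fixes both alkene geometries, because on each alkene the metal sits cis to the new C–C bond and protonolysis replaces it with retention. The forward step must achieve cross- and not homo-coupling (stepwise loading through 11) and must place each aryl group next to zirconium.

**5 back to 3, 2 and 1; 10 back to 8, 7 and 6.** The C8–C9 bond (methyl to alkyne carbon) and the C7≡C8 triple bond are cut back to an aldehyde C=O, a one-carbon homologation, and then the O–benzyl bonds are cut. This reaches 1 and 6, which are commercial and already carry the full oxygen pattern of rings B and A. The forward organolithium step must tolerate aryl benzyl ethers.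

## Other disconnections considered

**Alternative 1:** the route that comes to mind first. The cut is the bond from C8 to the benzylic carbon of ring A in a trans-α,β-dibenzyl-γ-butyrolactone. The forward key step is the anti-selective alkylation of the enolate of the enantioenriched β-(arylmethyl)-γ-butyrolactone A1 with the ring A benzylic bromide, to give the trans-lactone A2. Reduction of the lactone and deoxygenation of both hydroxymethyl arms to methyl would follow. The chosen plan is preferred on three grounds:
- A2 carries two oxygenated carbons (C9, C9') that the target lacks, so three further operations serve only to remove oxygen.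
- The stereocentres are set one after the other, the first by a separate asymmetric step and the second by substrate control.
- The count comes to about eleven steps against nine, whereas the chosen route sets both centres on the final carbon skeleton with no redox detour.

**Alternative 2:** iterative 1,2-metallate homologation. The cuts are C7–C8, C8–C8' and C8'–C7' in sequence. The ring A benzylic boronic ester A3 would be homologated twice with an enantioenriched α-lithiated ethyl carbenoid (sparteine-derived) to the secondary boronic ester A4. A one-carbon homologation and a Suzuki–Miyaura coupling with a ring B aryl bromide would complete the chain. Reagent control should make the selectivity high, but the chosen plan is preferred: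
- Each stereocentre needs its own stoichiometric chiral reagent at low temperature.
- The chain grows one carbon at a time in a fully linear sequence, so convergence is lost.
- The chosen route sets both centres with one catalytic operation on a convergent intermediate.

**Alternative 3:** hidden twofold symmetry. All four methoxy groups of the bis-syringyl compound A5 are equivalent, so the target is formally its mono-O-demethyl derivative. The cut is C8–C8' into two identical halves. The forward sequence is homo-coupling of one syringyl C6–C3 unit, double hydrogenation to A5, then one chelation-assisted O-demethylation. This would shorten the front of the synthesis, but the chosen plan is preferred: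
- The two rings of A5 react independently, so the demethylation can only be statistical.
- It would give unchanged, mono- and bis-demethylated material of similar polarity at the last step.
- Differentiating the rings at the outset costs only one extra three-step branch.

Key step: step 8

**Assumptions**
- The (S)-configured phosphinooxazoline ligand is taken to give the (R,R) product. This rests on analogy with the sense of hydrogenation of (E)-1,2-diphenylpropene to (R)-1,2-diphenylpropane, whose stereocentre has the same substituent pattern (sp2 carbon, arylmethyl, methyl). If a model run shows the opposite sense, the (R)-ligand is used.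
- In the SMILES of zirconocene compounds, each η5-cyclopentadienyl ligand is written as a σ-bonded C5H5 group.

## Route

Step 1
Reactants: 1 syringaldehyde (4-hydroxy-3,5-dimethoxybenzaldehyde)
Product: 2 4-(benzyloxy)-3,5-dimethoxybenzaldehyde
Conditions: BnBr, K2CO3, DMF, 60 °C
Reagents that add atoms: benzyl bromide, BrCc1ccccc1
Why: Williamson ether synthesis; the phenoxide is alkylated cleanly in DMF despite the two flanking methoxy groups, and the aldehyde is inert to carbonate.

Step 2
Reactants: 2 4-(benzyloxy)-3,5-dimethoxybenzaldehyde
Product: 3 2-(benzyloxy)-5-(2,2-dibromovinyl)-1,3-dimethoxybenzene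
Conditions: CBr4 (2 equiv), PPh3 (4 equiv), CH2Cl2, 0 °C
Reagents that add atoms: carbon tetrabromide, BrC(Br)(Br)Br
Why: First stage of the Corey–Fuchs reaction; the ylide Ph3P=CBr2 formed in the flask olefinates the aldehyde in a Wittig reaction, and aryl ethers are inert.

Step 3
Reactants: 3 2-(benzyloxy)-5-(2,2-dibromovinyl)-1,3-dimethoxybenzene
Product: 5 2-(benzyloxy)-1,3-dimethoxy-5-(prop-1-yn-1-yl)benzene, via lithium arylacetylide 4 (not isolated)
Conditions: n-BuLi (2.1 equiv), THF, −78 °C; then MeI, −78 °C to rt
Reagents that add atoms: iodomethane, CI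
Why: Second stage of the Corey–Fuchs reaction; bromine–lithium exchange, 1,2-shift of the carbenoid (Fritsch–Buttenberg–Wiechell) and deprotonation give acetylide 4, which is methylated in the same flask. Exchange at −78 °C is much faster than deprotonation of the OCH2Ph group.

Step 4
Reactants: 6 5-hydroxyvanillin (3,4-dihydroxy-5-methoxybenzaldehyde)
Product: 7 3,4-bis(benzyloxy)-5-methoxybenzaldehyde
Conditions: BnBr (2.4 equiv), K2CO3, DMF, 60 °C, under N2
Reagents that add atoms: benzyl bromide, BrCc1ccccc1
Why: Double Williamson ether synthesis; exclusion of air protects the catecholate until both oxygens are alkylated.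

Step 5
Reactants: 7 3,4-bis(benzyloxy)-5-methoxybenzaldehyde
Product: 8 1,2-bis(benzyloxy)-5-(2,2-dibromovinyl)-3-methoxybenzene
Conditions: CBr4 (2 equiv), PPh3 (4 equiv), CH2Cl2, 0 °C
Reagents that add atoms: carbon tetrabromide, BrC(Br)(Br)Br
Why: Corey–Fuchs dibromo-olefination, as in step 2.

Step 6
Reactants: 8 1,2-bis(benzyloxy)-5-(2,2-dibromovinyl)-3-methoxybenzene
Product: 10 1,2-bis(benzyloxy)-3-methoxy-5-(prop-1-yn-1-yl)benzene, via lithium arylacetylide 9 (not isolated)
Conditions: n-BuLi (2.1 equiv), THF, −78 °C; then MeI, −78 °C to rt
Reagents that add atoms: iodomethane, CI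
Why: Corey–Fuchs alkyne formation with methylation of acetylide 9 in the same flask, as in step 3.

Step 7
Reactants: 5 2-(benzyloxy)-1,3-dimethoxy-5-(prop-1-yn-1-yl)benzene; 10 1,2-bis(benzyloxy)-3-methoxy-5-(prop-1-yn-1-yl)benzene
Product: 13 1,2-bis(benzyloxy)-5-[(1E,3E)-4-(4-(benzyloxy)-3,5-dimethoxyphenyl)-2,3-dimethylbuta-1,3-dien-1-yl]-3-methoxybenzene, via zirconacyclopentene 11 (not isolated), via zirconacyclopentadiene 12 (not isolated)
Conditions: Cp2ZrCl2, EtMgBr (2 equiv), THF, −78 °C; 5, 0 °C; 10, 50 °C; then 3 M HCl, rt
Reagents that add atoms: none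
Why: Zirconocene-mediated alkyne–alkyne cross-coupling (reductive cyclodimerisation) followed by protodemetalation: Cp2ZrEt2 loses ethane to give Cp2Zr(ethylene), a divalent zirconium equivalent that couples with 5 to give 11, and at 50 °C 11 exchanges its ethylene for 10 to give 12. Aryl groups prefer the carbon next to zirconium, and the insertions are reversible, so the 2,5-diaryl-3,4-dimethyl metallacycle should be the thermodynamic product. Protonolysis of both Zr–C(sp2) bonds with retention puts hydrogen where zirconium stood, cis to the new C8–C8' bond on each alkene, which gives the (E,E)-diene only.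

Step 8
Reactants: 13 1,2-bis(benzyloxy)-5-[(1E,3E)-4-(4-(benzyloxy)-3,5-dimethoxyphenyl)-2,3-dimethylbuta-1,3-dien-1-yl]-3-methoxybenzene
Product: 16 (2R,3R)-1-[3,4-bis(benzyloxy)-5-methoxyphenyl]-4-[4-(benzyloxy)-3,5-dimethoxyphenyl]-2,3-dimethylbutane, via ring-A-side monoene 14 (not isolated), via ring-B-side monoene 15 (not isolated)
Conditions: [Ir(cod)(L)]BArF (2 mol%), H2 (50 bar), CH2Cl2, 25 °C; L = (S)-4-tert-butyl-2-[2-(di-o-tolylphosphanyl)phenyl]-4,5-dihydrooxazole, cod = 1,5-cyclooctadiene, BArF = tetrakis[3,5-bis(trifluoromethyl)phenyl]borate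
Reagents that add atoms: none
Why: Iridium-catalysed asymmetric hydrogenation of unfunctionalised trisubstituted aryl alkenes, run twice in one flask on a conjugated diene; the closest known cases are (E)-1,2-diphenylpropene and 2,3-diaryl-1,3-butadienes with cationic iridium N,P or N,carbene catalysts. Mechanism: hydrogen removes cod, the iridium dihydride binds one C=C, and migratory insertion followed by reductive elimination (a trivalent/pentavalent iridium cycle) delivers both hydrogens syn to one face, a 1,2-addition that passes through no allyl intermediate, so 1,4-addition to the tetrasubstituted alkene is not expected. No ring is closed. C8 and C8' are both set by the catalyst and not by the substrate: the ligand pocket accepts each Ar–CH=C(CH3)– unit only with its vinylic hydrogen in the hindered quadrant, and because the two units of 13 are related by the local twofold axis the same face is chosen twice, giving the like (R,R) pair and not the (R,S) isomer. The first addition gives 14 and 15, each still a styrene-type trisubstituted alkene, and both converge on 16 under the same control; the new allylic stereocentre exerts little bias because the substituent cis to it on the alkene is hydrogen, so 1,3-allylic strain is small. The step needs pure (E,E) geometry, since a Z alkene would invert the centre it forms, and the metallacycle of step 7 secures this. A molecule reduced with the wrong sense at one alkene ends as the (R,S) diastereomer, so the enantiomeric purity of (R,R)-16 should be higher than the selectivity of a single addition, at the cost of some diastereomer to remove. Aryl, methyl and benzyl ethers do not bind the cationic metal and are not hydrogenolysed under homogeneous conditions.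

Step 9
Reactants: 16 (2R,3R)-1-[3,4-bis(benzyloxy)-5-methoxyphenyl]-4-[4-(benzyloxy)-3,5-dimethoxyphenyl]-2,3-dimethylbutane
Product: 17 Sauriol B, 5-[(2R,3R)-4-(4-hydroxy-3,5-dimethoxyphenyl)-2,3-dimethylbutyl]-3-methoxybenzene-1,2-diol
Conditions: H2 (1 atm), Pd/C (10 wt%), EtOAc–MeOH, rt; filtration and concentration under Ar
Reagents that add atoms: none
Why: Hydrogenolysis of three aryl benzyl ethers; aryl methyl ethers and the benzylic C–C bonds at C7 and C7' are inert, and the stereocentres bear no group that could epimerise or be reduced.

## Compound list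

1 | syringaldehyde (4-hydroxy-3,5-dimethoxybenzaldehyde) | COc1cc(C=O)cc(OC)c1O | starting material
2 | 4-(benzyloxy)-3,5-dimethoxybenzaldehyde | COc1cc(C=O)cc(OC)c1OCc1ccccc1 | intermediate
3 | 2-(benzyloxy)-5-(2,2-dibromovinyl)-1,3-dimethoxybenzene | COc1cc(C=C(Br)Br)cc(OC)c1OCc1ccccc1 | intermediate
4 | lithium [4-(benzyloxy)-3,5-dimethoxyphenyl]acetylide | [Li]C#Cc1cc(OC)c(OCc2ccccc2)c(OC)c1 | intermediate (not isolated)
5 | 2-(benzyloxy)-1,3-dimethoxy-5-(prop-1-yn-1-yl)benzene | CC#Cc1cc(OC)c(OCc2ccccc2)c(OC)c1 | intermediate
6 | 5-hydroxyvanillin (3,4-dihydroxy-5-methoxybenzaldehyde) | COc1cc(C=O)cc(O)c1O | starting material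
7 | 3,4-bis(benzyloxy)-5-methoxybenzaldehyde | COc1cc(C=O)cc(OCc2ccccc2)c1OCc1ccccc1 | intermediate
8 | 1,2-bis(benzyloxy)-5-(2,2-dibromovinyl)-3-methoxybenzene | COc1cc(C=C(Br)Br)cc(OCc2ccccc2)c1OCc1ccccc1 | intermediate
9 | lithium [3,4-bis(benzyloxy)-5-methoxyphenyl]acetylide | [Li]C#Cc1cc(OC)c(OCc2ccccc2)c(OCc2ccccc2)c1 | intermediate (not isolated)
10 | 1,2-bis(benzyloxy)-3-methoxy-5-(prop-1-yn-1-yl)benzene | CC#Cc1cc(OC)c(OCc2ccccc2)c(OCc2ccccc2)c1 | intermediate
11 | 1,1-bis(η5-cyclopentadienyl)-2-[4-(benzyloxy)-3,5-dimethoxyphenyl]-3-methyl-1-zirconacyclopent-2-ene | CC1=C(c2cc(OC)c(OCc3ccccc3)c(OC)c2)[Zr](C2C=CC=C2)(C2C=CC=C2)CC1 | intermediate (not isolated)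
12 | 1,1-bis(η5-cyclopentadienyl)-2-[4-(benzyloxy)-3,5-dimethoxyphenyl]-5-[3,4-bis(benzyloxy)-5-methoxyphenyl]-3,4-dimethyl-1-zirconacyclopenta-2,4-diene | CC1=C(c2cc(OC)c(OCc3ccccc3)c(OC)c2)[Zr](C2C=CC=C2)(C2C=CC=C2)C(c2cc(OC)c(OCc3ccccc3)c(OCc3ccccc3)c2)=C1C | intermediate (not isolated)
13 | 1,2-bis(benzyloxy)-5-[(1E,3E)-4-(4-(benzyloxy)-3,5-dimethoxyphenyl)-2,3-dimethylbuta-1,3-dien-1-yl]-3-methoxybenzene | COc1cc(/C=C(C)/C(C)=C/c2cc(OC)c(OCc3ccccc3)c(OC)c2)cc(OCc2ccccc2)c1OCc1ccccc1 | intermediate
14 | 1,2-bis(benzyloxy)-5-[(2R,3E)-4-(4-(benzyloxy)-3,5-dimethoxyphenyl)-2,3-dimethylbut-3-en-1-yl]-3-methoxybenzene | COc1cc(C[C@@H](C)/C(C)=C/c2cc(OC)c(OCc3ccccc3)c(OC)c2)cc(OCc2ccccc2)c1OCc1ccccc1 | intermediate (not isolated)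
15 | 2-(benzyloxy)-5-[(2R,3E)-4-(3,4-bis(benzyloxy)-5-methoxyphenyl)-2,3-dimethylbut-3-en-1-yl]-1,3-dimethoxybenzene | COc1cc(/C=C(C)/[C@H](C)Cc2cc(OC)c(OCc3ccccc3)c(OC)c2)cc(OCc2ccccc2)c1OCc1ccccc1 | intermediate (not isolated)
16 | (2R,3R)-1-[3,4-bis(benzyloxy)-5-methoxyphenyl]-4-[4-(benzyloxy)-3,5-dimethoxyphenyl]-2,3-dimethylbutane | COc1cc(C[C@@H](C)[C@H](C)Cc2cc(OC)c(OCc3ccccc3)c(OC)c2)cc(OCc2ccccc2)c1OCc1ccccc1 | intermediate
17 | Sauriol B, 5-[(2R,3R)-4-(4-hydroxy-3,5-dimethoxyphenyl)-2,3-dimethylbutyl]-3-methoxybenzene-1,2-diol | COc1cc(C[C@@H](C)[C@H](C)Cc2cc(OC)c(O)c(OC)c2)cc(O)c1O | target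

## Step count and least certain steps

Total step count: 9. Longest linear sequence: 6 steps (1 to 2 to 3 to 5, then 13, 16, 17; the branch from 6 is of equal length).

**Step 8 (key step).** Three things are most likely to go wrong.
- The second addition may proceed with eroded facial selectivity if the allylic stereocentre of 14 or 15 opposes the catalyst. This would raise the share of the (R,S) diastereomer, which is hard to separate from 16.
- The conjugated diene may chelate iridium as an η4 ligand, as cod does, and slow turnover.
- The reaction may stall at the monoene, or the remaining alkene may isomerise out of conjugation.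

The fallback uses the classical lactone logic with known reactions only. It sets out from 7 and 2 and returns at 16.
- Stobbe condensation of 7 with dimethyl succinate (NaOMe, MeOH, reflux) should give the (E)-arylidenesuccinic acid monomethyl ester F1.
- Hydrogenation of this chelating substrate with [Rh(cod)(Me-DuPhos)]BF4, in the antipode that delivers the (R)-acid, should give the (R)-arylmethylsuccinic acid monomethyl ester F2.
- Reduction of the ester arm of its potassium salt with Ca(BH4)2 and acid lactonisation should give the (R)-β-arylmethyl-γ-butyrolactone F3.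
- In parallel, NaBH4 reduces 2 to the benzylic alcohol F4, and PBr3 converts it into the benzylic bromide F5.
- Alkylation of the LiN(SiMe3)2 enolate of F3 with F5, anti to the β-substituent, should give the (3R,4R)-trans-lactone F6.
- LiAlH4 should give the (2R,3R)-diol F7, MsCl and Et3N the bis-mesylate F8, and LiAlH4 then replaces both sulfonates by hydride to give 16.

**Step 7.** The two alkynes are electronically almost identical. Exchange of the first alkyne out of 11 at 50 °C would scramble the partners and give homo-dimers that differ from 13 only by benzyl against methyl. The electron-rich aryl groups may also favour the carbon next to zirconium less strongly, which would let a 2,4-diaryl metallacycle form. The fallback sets out from 5 and 10 and returns at 13.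
- Borylcupration–protonation of 5 (CuCl, Xantphos, NaOtBu, B2pin2, MeOH, THF) places boron on the methyl-bearing carbon by syn addition and should give the ring-B (Z)-alkenyl pinacol boronate F9.
- The same reaction on 10 should give the ring-A (Z)-alkenyl pinacol boronate F10.
- Iodination of F10 with retention (I2, NaOH, THF–H2O) should give the ring-A (E)-alkenyl iodide F11.
- Suzuki–Miyaura coupling of F9 with F11 (Pd(PPh3)4, a zerovalent palladium catalyst, aqueous K3PO4, dioxane, 80 °C) joins C8 to C8' with retention at both alkenes and gives 13.

**Step 6.** n-BuLi may deprotonate one of the two OCH2Ph groups in competition with bromine–lithium exchange, leading to 1,2-Wittig rearrangement of a benzyl ether. Methylation of the acetylide may also be incomplete. Step 3 is the same reaction with one benzyl ether fewer and is judged safer. The fallback avoids alkyllithium altogether; it sets out from 7 and returns at 10.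
- Seyferth–Gilbert homologation of 7 with dimethyl (1-diazo-2-oxopropyl)phosphonate (K2CO3, MeOH, rt) should give the terminal arylacetylene F12.
- Deprotonation with LiN(SiMe3)2 (THF, −78 °C) and MeI then gives 10.

**Step 9.** The freed catechol may be oxidised by air on the palladium surface or during filtration, giving quinone-derived material. Cleavage may also stall at a mono- or bis-benzyl ether if the catalyst is poisoned. The fallback changes the mechanism from hydrogenolysis to Lewis acid cleavage with a cation scavenger: BCl3 and pentamethylbenzene in CH2Cl2 at −78 °C, from 16 directly to 17, at a temperature where aryl methyl ethers are not cleaved. It makes no new compound (F0).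

## Further compounds

F1 | step 8 | (E)-4-[3,4-bis(benzyloxy)-5-methoxyphenyl]-3-(methoxycarbonyl)but-3-enoic acid | COC(=O)/C(CC(=O)O)=C/c1cc(OC)c(OCc2ccccc2)c(OCc2ccccc2)c1
F2 | step 8 | (R)-4-[3,4-bis(benzyloxy)-5-methoxyphenyl]-3-(methoxycarbonyl)butanoic acid | COc1cc(C[C@H](CC(=O)O)C(=O)OC)cc(OCc2ccccc2)c1OCc1ccccc1
F3 | step 8 | (R)-4-[3,4-bis(benzyloxy)-5-methoxybenzyl]dihydrofuran-2(3H)-one | COc1cc(C[C@H]2COC(=O)C2)cc(OCc2ccccc2)c1OCc1ccccc1
F4 | step 8 | [4-(benzyloxy)-3,5-dimethoxyphenyl]methanol | COc1cc(CO)cc(OC)c1OCc1ccccc1
F5 | step 8 | 2-(benzyloxy)-5-(bromomethyl)-1,3-dimethoxybenzene | COc1cc(CBr)cc(OC)c1OCc1ccccc1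
F6 | step 8 | (3R,4R)-3-[4-(benzyloxy)-3,5-dimethoxybenzyl]-4-[3,4-bis(benzyloxy)-5-methoxybenzyl]dihydrofuran-2(3H)-one | COc1cc(C[C@H]2COC(=O)[C@@H]2Cc2cc(OC)c(OCc3ccccc3)c(OC)c2)cc(OCc2ccccc2)c1OCc1ccccc1
F7 | step 8 | (2R,3R)-2-[3,4-bis(benzyloxy)-5-methoxybenzyl]-3-[4-(benzyloxy)-3,5-dimethoxybenzyl]butane-1,4-diol | COc1cc(C[C@@H](CO)[C@H](CO)Cc2cc(OC)c(OCc3ccccc3)c(OC)c2)cc(OCc2ccccc2)c1OCc1ccccc1
F8 | step 8 | (2R,3R)-2-[3,4-bis(benzyloxy)-5-methoxybenzyl]-3-[4-(benzyloxy)-3,5-dimethoxybenzyl]butane-1,4-diyl dimethanesulfonate | COc1cc(C[C@@H](COS(C)(=O)=O)[C@H](COS(C)(=O)=O)Cc2cc(OC)c(OCc3ccccc3)c(OC)c2)cc(OCc2ccccc2)c1OCc1ccccc1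
F9 | step 7 | 2-[(Z)-1-(4-(benzyloxy)-3,5-dimethoxyphenyl)prop-1-en-2-yl]-4,4,5,5-tetramethyl-1,3,2-dioxaborolane | C/C(B1OC(C)(C)C(C)(C)O1)=C\c1cc(OC)c(OCc2ccccc2)c(OC)c1
F10 | step 7 | 2-[(Z)-1-(3,4-bis(benzyloxy)-5-methoxyphenyl)prop-1-en-2-yl]-4,4,5,5-tetramethyl-1,3,2-dioxaborolane | C/C(B1OC(C)(C)C(C)(C)O1)=C\c1cc(OC)c(OCc2ccccc2)c(OCc2ccccc2)c1
F11 | step 7 | 1,2-bis(benzyloxy)-5-[(E)-2-iodoprop-1-en-1-yl]-3-methoxybenzene | C/C(I)=C\c1cc(OC)c(OCc2ccccc2)c(OCc2ccccc2)c1
F12 | step 6 | 1,2-bis(benzyloxy)-5-ethynyl-3-methoxybenzene | C#Cc1cc(OC)c(OCc2ccccc2)c(OCc2ccccc2)c1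
F0 | step 9 | none | none
A1 | alternative 1 | (R)-4-[4-(benzyloxy)-3,5-dimethoxybenzyl]dihydrofuran-2(3H)-one | O=C1OC[C@@H](C1)Cc1cc(OC)c(OCc2ccccc2)c(OC)c1
A2 | alternative 1 | (3R,4R)-3-[3,4-bis(benzyloxy)-5-methoxybenzyl]-4-[4-(benzyloxy)-3,5-dimethoxybenzyl]dihydrofuran-2(3H)-one | COc1cc(C[C@H]2C(=O)OC[C@@H]2Cc2cc(OC)c(OCc3ccccc3)c(OC)c2)cc(OCc2ccccc2)c1OCc1ccccc1
A3 | alternative 2 | 2-[3,4-bis(benzyloxy)-5-methoxybenzyl]-4,4,5,5-tetramethyl-1,3,2-dioxaborolane | COc1cc(CB2OC(C)(C)C(C)(C)O2)cc(OCc2ccccc2)c1OCc1ccccc1
A4 | alternative 2 | 2-[(2S,3R)-4-(3,4-bis(benzyloxy)-5-methoxyphenyl)-3-methylbutan-2-yl]-4,4,5,5-tetramethyl-1,3,2-dioxaborolane | COc1cc(C[C@@H](C)[C@H](C)B2OC(C)(C)C(C)(C)O2)cc(OCc2ccccc2)c1OCc1ccccc1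
A5 | alternative 3 | 4,4'-[(2R,3R)-2,3-dimethylbutane-1,4-diyl]bis(2,6-dimethoxyphenol) | COc1cc(C[C@@H](C)[C@H](C)Cc2cc(OC)c(O)c(OC)c2)cc(OC)c1O
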